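The oxolane is disconnected at O1–C2, the ring C–O bond whose carbon carries its aryl ring trans to the C3 methyl. Because both aryl rings are the same 4-oxygenated 3,5-dimethoxyphenyl ring and the C3/C4 methyls are trans, this cut reveals a twofold-symmetric (1R,2S,3S,4R)-1,4-diaryl-2,3-dimethylbutane-1,4-diol with homotopic benzylic carbinols. Monosulfonylation of either hydroxyl and 5-exo displacement by the other closes the ring with inversion at C2 and retention at C5, turning the symmetric diol into the unsymmetrical 2,3-trans-3,4-trans-4,5-cis skeleton in one operation. The diol arises from an auxiliary-controlled oxidative enolate homocoupling, a twofold Weinreb ketone synthesis and a catalyst-controlled double ketone reduction.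

Key step: step 7

Remark: oxolane numbering used throughout is O1, C2 (aryl trans to the C3 methyl, closed in the key step), C3, C4, C5 (aryl cis to the C4 methyl); with it the target is (2S,3S,4S,5R).

Step 1
Reactants: 1 (R)-4-benzyl-3-propionyloxazolidin-2-one
Product: 3 (2S,3S)-1,4-bis[(R)-4-benzyl-2-oxooxazolidin-3-yl]-2,3-dimethylbutane-1,4-dione, via lithium Z-enolate 2 (not isolated)
Conditions: LiN(i-Pr)2 (1.1 equiv), THF, −78 °C; then TiCl4 (1.1 equiv), −78 °C to rt
Reagents that add atoms: (R)-4-benzyl-3-propionyloxazolidin-2-one (second molecule of compound 1), CCC(=O)N1[C@H](Cc2ccccc2)COC1=O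
Why: Oxidative enolate homocoupling, a union of the nucleophilic α-carbons of two molecules of 1: tetravalent titanium oxidizes the chelated Z-enolate (going to trivalent titanium), and each new C–C bond should form on the face opposite the C4 benzyl group of the (R)-auxiliary, making both new centers S, with minor diastereomers removed by crystallization or chromatography.

Step 2
Reactants: 3 (2S,3S)-1,4-bis[(R)-4-benzyl-2-oxooxazolidin-3-yl]-2,3-dimethylbutane-1,4-dione
Product: 5 (2S,3S)-2,3-dimethylbutanedioic acid, via diperoxy acid 4 (not isolated)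
Conditions: LiOH, H2O2, THF/H2O, 0 °C; then Na2SO3; then HCl
Reagents that add atoms: hydrogen peroxide (acting as LiOOH), OO
Why: Evans auxiliary cleavage with LiOOH, in which the hydroperoxide anion attacks the exocyclic imide carbonyl even of hindered imides, sulfite reduces the peracid, and the weakly basic medium should leave both α-centers untouched.

Step 3
Reactants: 5 (2S,3S)-2,3-dimethylbutanedioic acid
Product: 6 (2S,3S)-N1,N4-dimethoxy-N1,N4,2,3-tetramethylbutanediamide
Conditions: MeNHOMe·HCl (2.4 equiv), EDC·HCl (2.4 equiv), HOBt, i-Pr2NEt, CH2Cl2, 0 °C to rt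
Reagents that add atoms: N,O-dimethylhydroxylamine hydrochloride, CNOC.Cl
Why: Carbodiimide amide coupling (Weinreb amide formation), in which both carboxyl groups are activated in turn and each acylates one molecule of the hydroxylamine under conditions that do not enolize the α-centers.

Step 4
Reactants: 7 4-bromo-2,6-dimethoxyphenol
Product: 8 (4-bromo-2,6-dimethoxyphenoxy)(tert-butyl)dimethylsilane
Conditions: TBSCl, imidazole, DMF, rt
Reagents that add atoms: tert-butyldimethylsilyl chloride, CC(C)(C)[Si](C)(C)Cl
Why: Standard silyl ether formation, giving a phenol protecting group that should survive Grignard formation, borane reduction and sulfonylation and leave with fluoride at the end.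

Step 5
Reactants: 8 (4-bromo-2,6-dimethoxyphenoxy)(tert-butyl)dimethylsilane; 6 (2S,3S)-N1,N4-dimethoxy-N1,N4,2,3-tetramethylbutanediamide
Product: 10 (2S,3S)-1,4-bis[4-(tert-butyldimethylsilyloxy)-3,5-dimethoxyphenyl]-2,3-dimethylbutane-1,4-dione, via aryl Grignard reagent 9 (not isolated)
Conditions: 8 (2.5 equiv), Mg, THF, 50 °C; then 6 (1 equiv), THF, 0 °C to rt; aq. NH4Cl
Reagents that add atoms: (4-bromo-2,6-dimethoxyphenoxy)(tert-butyl)dimethylsilane (second molecule of compound 8), COc1cc(Br)cc(OC)c1O[Si](C)(C)C(C)(C)C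
Why: Twofold Weinreb ketone synthesis, in which each of the two amide groups takes up one aryl Grignard unit and forms a stable magnesium chelate that collapses to the aryl ketone only on work-up, so over-addition and enolization of the α-centers should be avoided.

Step 6
Reactants: 10 (2S,3S)-1,4-bis[4-(tert-butyldimethylsilyloxy)-3,5-dimethoxyphenyl]-2,3-dimethylbutane-1,4-dione
Product: 11 (1R,2S,3S,4R)-1,4-bis[4-(tert-butyldimethylsilyloxy)-3,5-dimethoxyphenyl]-2,3-dimethylbutane-1,4-diol
Conditions: the appropriate enantiomer of 2-methyl-CBS-oxazaborolidine [1-methyl-3,3-diphenyltetrahydro-1H,3H-pyrrolo[1,2-c][1,3,2]oxazaborole, C18H20BNO] (0.4 equiv), BH3·SMe2, THF, −20 °C to 0 °C; MeOH quench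
Reagents that add atoms: none
Why: Corey–Bakshi–Shibata reduction, established for 1,4-diaryl-1,4-diketones: with aryl as the large group the chosen catalyst enantiomer should give the (R)-carbinol at both homotopic ketones, overriding the weaker Felkin–Anh bias of the α-methyl centers, and the all-syn (1R,2S,3S,4R) diol is freed from carbinol epimers by chromatography.

Step 7
Reactants: 11 (1R,2S,3S,4R)-1,4-bis[4-(tert-butyldimethylsilyloxy)-3,5-dimethoxyphenyl]-2,3-dimethylbutane-1,4-diol
Product: 13 (2S,3S,4S,5R)-2,5-bis[4-(tert-butyldimethylsilyloxy)-3,5-dimethoxyphenyl]-3,4-dimethyloxolane, via monomesylate 12 (not isolated)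
Conditions: Ms2O (1.05 equiv, slow addition), Et3N, CH2Cl2, −20 °C to rt
Reagents that add atoms: none
Why: One of the two homotopic benzylic hydroxyls of the twofold-symmetric diol is sulfonylated to monomesylate 12, and the remaining hydroxyl four atoms away displaces the mesylate to form O1–C2. The closest known reaction type is the cyclodehydration of 1,4-diaryl-2,3-dimethylbutane-1,4-diols to 2,5-diaryloxolanes by monosulfonylation (intramolecular Williamson-type etherification). The oxolane ring closes in the 5-exo-tet mode. The new C2 configuration should result from inversion of the (R)-carbinol; should the para-silyloxyaryl ring let the mesylate ionize first, the benzylic cation closes with minimized A(1,3) strain (C3–H in the aryl plane, oxygen entering anti to the C3 methyl) to the same 2,3-trans arrangement, while C5 keeps its configuration because its C–O bond is never broken. The step needs monoactivation and kinetic control: the twofold axis makes either monomesylate give the same product, the five-membered closure should outrun a second sulfonylation, and chloride-free Ms2O with excess amine excludes double inversion through a benzylic chloride and acid-induced ring opening at C5.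

Step 8
Reactants: 13 (2S,3S,4S,5R)-2,5-bis[4-(tert-butyldimethylsilyloxy)-3,5-dimethoxyphenyl]-3,4-dimethyloxolane
Product: 14 4,4'-[(2S,3S,4S,5R)-3,4-dimethyloxolane-2,5-diyl]bis(2,6-dimethoxyphenol)
Conditions: Bu4NF, AcOH, THF, 0 °C to rt
Reagents that add atoms: none
Why: Fluoride-induced cleavage of the two aryl silyl ethers, buffered with acetic acid so that no free phenoxide can open the benzylic ether bonds and erode C2 or C5.

Compound list
1 | (R)-4-benzyl-3-propionyloxazolidin-2-one | CCC(=O)N1[C@H](Cc2ccccc2)COC1=O | starting material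
2 | lithium (Z)-1-[(R)-4-benzyl-2-oxooxazolidin-3-yl]prop-1-en-1-olate | C/C=C(\O[Li])N1[C@H](Cc2ccccc2)COC1=O | intermediate (not isolated)
3 | (2S,3S)-1,4-bis[(R)-4-benzyl-2-oxooxazolidin-3-yl]-2,3-dimethylbutane-1,4-dione | O=C1OC[C@@H](Cc2ccccc2)N1C(=O)[C@@H](C)[C@H](C)C(=O)N1[C@H](Cc2ccccc2)COC1=O | intermediate
4 | (2S,3S)-2,3-dimethylbutanediperoxoic acid (present as its lithium salt) | OOC(=O)[C@@H](C)[C@H](C)C(=O)OO | intermediate (not isolated)
5 | (2S,3S)-2,3-dimethylbutanedioic acid | OC(=O)[C@@H](C)[C@H](C)C(=O)O | intermediate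
6 | (2S,3S)-N1,N4-dimethoxy-N1,N4,2,3-tetramethylbutanediamide | CON(C)C(=O)[C@@H](C)[C@H](C)C(=O)N(C)OC | intermediate
7 | 4-bromo-2,6-dimethoxyphenol | COc1cc(Br)cc(OC)c1O | starting material
8 | (4-bromo-2,6-dimethoxyphenoxy)(tert-butyl)dimethylsilane | COc1cc(Br)cc(OC)c1O[Si](C)(C)C(C)(C)C | intermediate
9 | [4-(tert-butyldimethylsilyloxy)-3,5-dimethoxyphenyl]magnesium bromide | COc1cc([Mg]Br)cc(OC)c1O[Si](C)(C)C(C)(C)C | intermediate (not isolated)
10 | (2S,3S)-1,4-bis[4-(tert-butyldimethylsilyloxy)-3,5-dimethoxyphenyl]-2,3-dimethylbutane-1,4-dione | COc1cc(cc(OC)c1O[Si](C)(C)C(C)(C)C)C(=O)[C@@H](C)[C@H](C)C(=O)c1cc(OC)c(O[Si](C)(C)C(C)(C)C)c(OC)c1 | intermediate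
11 | (1R,2S,3S,4R)-1,4-bis[4-(tert-butyldimethylsilyloxy)-3,5-dimethoxyphenyl]-2,3-dimethylbutane-1,4-diol | COc1cc(cc(OC)c1O[Si](C)(C)C(C)(C)C)[C@H](O)[C@@H](C)[C@H](C)[C@@H](O)c1cc(OC)c(O[Si](C)(C)C(C)(C)C)c(OC)c1 | intermediate
12 | (1R,2S,3S,4R)-4-hydroxy-1,4-bis[4-(tert-butyldimethylsilyloxy)-3,5-dimethoxyphenyl]-2,3-dimethylbutyl methanesulfonate | COc1cc(cc(OC)c1O[Si](C)(C)C(C)(C)C)[C@H](OS(C)(=O)=O)[C@@H](C)[C@H](C)[C@@H](O)c1cc(OC)c(O[Si](C)(C)C(C)(C)C)c(OC)c1 | intermediate (not isolated)
13 | (2S,3S,4S,5R)-2,5-bis[4-(tert-butyldimethylsilyloxy)-3,5-dimethoxyphenyl]-3,4-dimethyloxolane | COc1cc([C@H]2O[C@@H](c3cc(OC)c(O[Si](C)(C)C(C)(C)C)c(OC)c3)[C@@H](C)[C@@H]2C)cc(OC)c1O[Si](C)(C)C(C)(C)C | intermediate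
14 | 4,4'-[(2S,3S,4S,5R)-3,4-dimethyloxolane-2,5-diyl]bis(2,6-dimethoxyphenol) | COc1cc([C@H]2O[C@@H](c3cc(OC)c(O)c(OC)c3)[C@@H](C)[C@@H]2C)cc(OC)c1O | target

Total step count: 8. Longest linear sequence: 7 steps (steps 1, 2, 3, 5, 6, 7, 8).

Steps most likely to fail

Step 6. The catalyst has to override the Felkin–Anh bias of each α-methyl ketone (a mismatched case), so hydride delivery may become poorly face-selective and give carbinol epimers. The fallback sets out from compound 6: the bis-Weinreb amide would be reduced with i-Bu2AlH (CH2Cl2, −78 °C) to (2S,3S)-2,3-dimethylbutanedial F1, which would be treated without purification with an excess of Grignard reagent 9 (THF, −78 °C). Felkin–Anh addition of the aryl nucleophile to an α-methyl aldehyde is then the matched pathway to the same syn carbinols, and the route is rejoined at compound 11.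

Step 7. The mesylate may ionize and lose a proton to a styrene, or both hydroxyls may be sulfonylated before the ring closes. The fallback sets out from compound 11: MnO2 (CH2Cl2, rt) would oxidize one benzylic alcohol to (2S,3S,4R)-4-hydroxy-1,4-bis[4-(tert-butyldimethylsilyloxy)-3,5-dimethoxyphenyl]-2,3-dimethylbutan-1-one F2, which closes reversibly to the cyclic hemiketal (3S,4S,5R)-2,5-bis[4-(tert-butyldimethylsilyloxy)-3,5-dimethoxyphenyl]-3,4-dimethyloxolan-2-ol F3 and so forms the same O1–C2 bond while shielding the second alcohol from oxidation. Et3SiH and BF3·OEt2 (CH2Cl2, −78 °C) would then reduce the derived oxocarbenium ion. In the envelope that keeps both methyls pseudo-equatorial the C5 aryl group is pseudo-axial, so hydride should enter C2 by inside attack on the face anti to the C4 methyl and C5 aryl groups. This would give the 2,3-trans oxolane and rejoin the route at compound 13.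

Step 1. Facial control in the radical dimerization may be incomplete, and competing reduction or over-oxidation of the enolate may lower conversion. The fallback sets out from compound 1: its enolate 2 would be alkylated (THF, −78 °C) with benzyl (S)-2-(trifluoromethylsulfonyloxy)propanoate F4, made from benzyl (S)-lactate, Tf2O and 2,6-lutidine. SN2 displacement with inversion at the lactate carbon, under auxiliary control at the enolate carbon, would give benzyl (2S,3S)-4-[(R)-4-benzyl-2-oxooxazolidin-3-yl]-2,3-dimethyl-4-oxobutanoate F5; LiOH/H2O2 followed by excess LiOH would remove the auxiliary and the benzyl ester and rejoin the route at compound 5.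

Further compounds
F1 | step 6 | (2S,3S)-2,3-dimethylbutanedial | O=C[C@@H](C)[C@H](C)C=O
F2 | step 7 | (2S,3S,4R)-4-hydroxy-1,4-bis[4-(tert-butyldimethylsilyloxy)-3,5-dimethoxyphenyl]-2,3-dimethylbutan-1-one | COc1cc(cc(OC)c1O[Si](C)(C)C(C)(C)C)C(=O)[C@@H](C)[C@H](C)[C@@H](O)c1cc(OC)c(O[Si](C)(C)C(C)(C)C)c(OC)c1
F3 | step 7 | (3S,4S,5R)-2,5-bis[4-(tert-butyldimethylsilyloxy)-3,5-dimethoxyphenyl]-3,4-dimethyloxolan-2-ol (both C2 epimers) | COc1cc(C2(O)O[C@@H](c3cc(OC)c(O[Si](C)(C)C(C)(C)C)c(OC)c3)[C@@H](C)[C@@H]2C)cc(OC)c1O[Si](C)(C)C(C)(C)C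
F4 | step 1 | benzyl (S)-2-(trifluoromethylsulfonyloxy)propanoate | C[C@H](OS(=O)(=O)C(F)(F)F)C(=O)OCc1ccccc1
F5 | step 1 | benzyl (2S,3S)-4-[(R)-4-benzyl-2-oxooxazolidin-3-yl]-2,3-dimethyl-4-oxobutanoate | O=C(OCc1ccccc1)[C@@H](C)[C@H](C)C(=O)N1[C@H](Cc2ccccc2)COC1=O
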